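1. If each target cost one partner, Monday's flask could not be short of partner: target stands at 52.8% of the charge at the last reading, so that ledger leaves 47.2% of the partner unused, yet the readings are flattening.

| setting | Monday's | Friday's | Saturday's |
|---|---|---|---|
| starting material | 0.0800 M | 0.120 M | 0.0800 M |
| partner | 0.0800 M | 0.0800 M | 0.160 M |
| free catalyst | 0.00160 M | 0.00160 M | 0.00320 M |
| time |  |  | 37 h |

- Monday's run (time / h: [target] / M): 1.5: 0.00855; 2.3: 0.01180; 3.7: 0.01681; 5.9: 0.02301; 9.3: 0.02948; 15: 0.03580; 23: 0.03985; 37: 0.04224
- Friday's run (time / h: [target] / M): 1.5: 0.01189; 2.3: 0.01715; 3.7: 0.02418; 5.9: 0.03223; 9.3: 0.04032; 15: 0.04781; 23: 0.05265; 37: 0.05519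

(each reading ± 2 × 10⁻⁴ M)

- apparent order in [starting material] of the starting rate, round the charge of the Monday's run (the rate where two percent of its starting material have turned into target) (one fixed amount of target, the same in the runs compared)
- target in the Saturday's run at 37 h, as a share of the starting material charged

- Overall: starting material + partner -> target, with free catalyst as catalyst.
- Constant volume, constant temperature.
- Bound and free are read together.
- An order is taken over about fifteen percent of the charge, up and down.

2. Our reckoning supposes that target also consumes partner, giving side product, so each target lost has cost two partners. If we take partner to be at zero at the last reading, Monday's flask keeps an estimated 23.6% of its starting material.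

3. Let σ be the loss ratio (a selectivity factor), the speed of the loss step over the main step at equal fractions of target and starting material, with the free catalyst charge held at Monday's. With x the fraction of starting material left, the target fraction is (x^σ − x)/(1 − σ), whatever the clock says. Trying 0.5 and correcting by the misfit gives 0.418; going round once more gives 0.432.

4. On the same supposition, Friday's flask, the neighbour with the same free catalyst charge, keeps more starting material than Monday's, an estimated 43.7%. Monday's σ then gives it a target fraction of 46.2%, and the reading gives 46.0%.

5. Second readings, divided by mean partner, give an order in starting material of 1.01. Monday's main constant reads 0.934 L mol⁻¹ h⁻¹.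

6. Saturday's partner charge is twice its starting material. We assume the loss step uses no catalyst and that the main step finishes early, so target and partner stay equal. The target fraction is then 1 over (1 + σ·k·charge·time), with Monday's σ and Monday's main constant k, which gives 45.6%.

7. The forecast gives 0.98 and 94%, on the grounds that “A dying catalyst fits better.”

8. The flask gives 1.0 and 45.2%.

    2 free catalyst ⇌ catalyst dimer, settled at all times (41400 L mol⁻¹)
    catalyst dimer + starting material + partner → target + catalyst dimer (1476 L² mol⁻² h⁻¹)
    free catalyst + partner ⇌ idle catalyst-reagent complex, settled at all times (16.70 L mol⁻¹)
    target + partner → side product (0.4248 L mol⁻¹ h⁻¹)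

Saturday's flask falls short through the loss of target and partner to side product. The run without that step reaches 99.9% against 45.2%, and the step accounts for 100% of what is missing. Carried over, σ with Monday's constant counts 1.19 targets lost for each target standing in Saturday's flask at 37 h.

(The runs were computed with constants of no real substance; the scatter is artificial.)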